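## Retrosynthetic overview

1. Target ⇐ removal of two silyl ethers ⇐ 1,2-reduction of the C8 ketone under substrate control ⇐ C5 chlorination of a bis-silylated (7S)-azaphilone dione.
2. Azaphilone dione ⇐ hydroxylative dearomatisation of a resorcylaldehyde keto-aldehyde by an FAD-dependent monooxygenase; the product closes the pyran ring by itself. The carbocycle is bought as a benzene ring, so the pyran ring is the only ring made and it is made last.
3. Keto-aldehyde ⇐ aldehyde-directed alkyne hydration ⇐ Sonogashira union of 6-bromo-2,4-dihydroxy-3-methylbenzaldehyde with an (S)-configured dienynol.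
4. Dienynol ⇐ Wittig and Horner–Wadsworth–Emmons chain extension of (S)-4-silyloxy-2-methylbutanal ⇐ (S)-α-methyl-γ-butyrolactone ⇐ Ru(OAc)2(BINAP)-catalysed asymmetric hydrogenation of α-methylene-γ-butyrolactone (first stereocentre).
5. Bromoaldehyde ⇐ 2,6-dimethoxytoluene by C–H borylation, bromodeboronation, formylation and demethylation.

Assumption: the BINAP antipode written in step 1 is taken to be the one that gives the (S)-lactone (otherwise its mirror image is used), the monooxygenase homologue in step 16 is the one that gives the (7S)-bicyclic dione (AfoD type, not the 7R-selective AzaH type), and recombinant enzymes count as available.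

## Route

Step 1
Reactants: 1 3-methylenedihydrofuran-2(3H)-one (α-methylene-γ-butyrolactone)
Product: 2 (S)-3-methyldihydrofuran-2(3H)-one
Conditions: Ru(OAc)2[(R)-BINAP] (0.5 mol%), H2 (100 atm), CH2Cl2, 50 °C
Reagents that add atoms: none
Why: Asymmetric hydrogenation of the exocyclic alkene, bound to ruthenium through the lactone carbonyl, delivers H2 to one enantioface and sets the methyl-bearing stereocentre (S), the first stereocentre of the synthesis.

Step 2
Reactants: 2 (S)-3-methyldihydrofuran-2(3H)-one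
Product: 3 (S)-4-hydroxy-N-methoxy-N,2-dimethylbutanamide
Conditions: MeNH(OMe)·HCl, AlMe3, CH2Cl2, 0 °C to rt; aq. KNaC4H4O6 (potassium sodium tartrate) work-up; used crude
Reagents that add atoms: N,O-dimethylhydroxylamine hydrochloride, CNOC.Cl
Why: Weinreb aminolysis of the lactone with the aluminium amide opens the ring without touching the α-stereocentre and gives an amide that can later be reduced cleanly to the aldehyde.

Step 3
Reactants: 3 (S)-4-hydroxy-N-methoxy-N,2-dimethylbutanamide
Product: 4 (S)-4-((tert-butyldimethylsilyl)oxy)-N-methoxy-N,2-dimethylbutanamide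
Conditions: TBSCl, imidazole, DMF, rt
Reagents that add atoms: tert-butyldimethylsilyl chloride (TBSCl), CC(C)(C)[Si](C)(C)Cl
Why: Silylation of the primary alcohol stops relactonisation and prevents lactol formation in the next step.

Step 4
Reactants: 4 (S)-4-((tert-butyldimethylsilyl)oxy)-N-methoxy-N,2-dimethylbutanamide
Product: 5 (S)-4-((tert-butyldimethylsilyl)oxy)-2-methylbutanal
Conditions: i-Bu2AlH, THF, −78 °C; aq. KNaC4H4O6 work-up; used at once
Reagents that add atoms: none
Why: Weinreb amide reduction stops at the aldehyde oxidation level at −78 °C, and the cold neutral work-up avoids epimerisation of the α-methyl aldehyde.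

Step 5
Reactants: 5 (S)-4-((tert-butyldimethylsilyl)oxy)-2-methylbutanal; 6 ethyl 2-(triphenylphosphoranylidene)propanoate
Product: 7 ethyl (S,E)-6-((tert-butyldimethylsilyl)oxy)-2,4-dimethylhex-2-enoate
Conditions: CH2Cl2, rt, 16 h
Reagents that add atoms: none
Why: Wittig olefination with the stabilised ylide gives the (E)-trisubstituted enoate under neutral conditions that do not epimerise the aldehyde.

Step 6
Reactants: 7 ethyl (S,E)-6-((tert-butyldimethylsilyl)oxy)-2,4-dimethylhex-2-enoate
Product: 8 (S,E)-6-((tert-butyldimethylsilyl)oxy)-2,4-dimethylhex-2-en-1-ol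
Conditions: i-Bu2AlH (2.2 equiv), CH2Cl2, −78 °C
Reagents that add atoms: none
Why: Hydride 1,2-reduction of the enoate gives the allylic alcohol without touching the alkene or the silyl ether.

Step 7
Reactants: 8 (S,E)-6-((tert-butyldimethylsilyl)oxy)-2,4-dimethylhex-2-en-1-ol
Product: 9 (S,E)-6-((tert-butyldimethylsilyl)oxy)-2,4-dimethylhex-2-enal
Conditions: MnO2 (activated, excess), CH2Cl2, rt
Reagents that add atoms: none
Why: Allylic oxidation with MnO2 is selective for the allylic alcohol and keeps the alkene geometry.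

Step 8
Reactants: 9 (S,E)-6-((tert-butyldimethylsilyl)oxy)-2,4-dimethylhex-2-enal; 10 diethyl (3-(trimethylsilyl)prop-2-yn-1-yl)phosphonate
Product: 11 tert-butyl{[(S,4E,6E)-3,5-dimethyl-9-(trimethylsilyl)nona-4,6-dien-8-yn-1-yl]oxy}dimethylsilane
Conditions: LiN(SiMe3)2, THF, −78 °C, then 9, −78 to 0 °C
Reagents that add atoms: none
Why: Horner–Wadsworth–Emmons olefination with the lithiated propargylic phosphonate builds the new disubstituted alkene with high E selectivity and brings in the protected alkyne.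

Step 9
Reactants: 11 tert-butyl{[(S,4E,6E)-3,5-dimethyl-9-(trimethylsilyl)nona-4,6-dien-8-yn-1-yl]oxy}dimethylsilane
Product: 12 (S,4E,6E)-3,5-dimethylnona-4,6-dien-8-yn-1-ol
Conditions: TBAF (2.5 equiv), THF, 0 °C to rt
Reagents that add atoms: none
Why: Fluoride-mediated desilylation removes the alkynyl and the oxygen silyl groups together; the free primary alcohol is tolerated by the coupling, hydration and enzyme steps that follow.

Step 10
Reactants: 13 1,3-dimethoxy-2-methylbenzene (2,6-dimethoxytoluene)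
Product: 14 2-(3,5-dimethoxy-4-methylphenyl)-4,4,5,5-tetramethyl-1,3,2-dioxaborolane
Conditions: [Ir(OMe)(cod)]2 (1.5 mol%), dtbpy (3 mol%), B2pin2 (1.0 equiv), THF, 80 °C
Reagents that add atoms: bis(pinacolato)diboron (B2pin2), CC1(C)OB(OC1(C)C)B1OC(C)(C)C(C)(C)O1
Why: Iridium-catalysed C–H borylation is sterically controlled and goes to the only ring C–H with no ortho substituent, para to the methyl group.

Step 11
Reactants: 14 2-(3,5-dimethoxy-4-methylphenyl)-4,4,5,5-tetramethyl-1,3,2-dioxaborolane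
Product: 15 5-bromo-1,3-dimethoxy-2-methylbenzene
Conditions: CuBr2 (3 equiv), MeOH/H2O 1:1, 80 °C
Reagents that add atoms: copper dibromide (CuBr2), Br[Cu]Br
Why: Copper-mediated bromodeboronation (ipso substitution) puts bromine meta to both methoxy groups, a position that electrophilic bromination cannot reach.

Step 12
Reactants: 15 5-bromo-1,3-dimethoxy-2-methylbenzene
Product: 16 6-bromo-2,4-dimethoxy-3-methylbenzaldehyde
Conditions: Cl2CHOMe, TiCl4, CH2Cl2, −78 to 0 °C; then H2O
Reagents that add atoms: dichloromethyl methyl ether, COC(Cl)Cl; water, O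
Why: Rieche formylation (Friedel–Crafts type) attacks the position ortho and para to the two methoxy groups, and the two open positions are equivalent, so one aldehyde results.

Step 13
Reactants: 16 6-bromo-2,4-dimethoxy-3-methylbenzaldehyde
Product: 17 6-bromo-2,4-dihydroxy-3-methylbenzaldehyde
Conditions: BBr3 (4 equiv), CH2Cl2, −78 °C to rt; then H2O
Reagents that add atoms: none
Why: Lewis-acid ether cleavage with BBr3 frees both phenols before the sensitive side chain is attached; the aldehyde and aryl bromide are inert.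

Step 14
Reactants: 17 6-bromo-2,4-dihydroxy-3-methylbenzaldehyde; 12 (S,4E,6E)-3,5-dimethylnona-4,6-dien-8-yn-1-ol
Product: 18 2,4-dihydroxy-6-[(S,3E,5E)-9-hydroxy-5,7-dimethylnona-3,5-dien-1-yn-1-yl]-3-methylbenzaldehyde
Conditions: PdCl2(PPh3)2 (5 mol%), CuI (10 mol%), Et3N, DMF, 60 °C, degassed
Reagents that add atoms: none
Why: Sonogashira coupling joins the two fragments; the ortho-formyl group activates the C–Br bond and the free phenols and alcohol are tolerated under amine base.

Step 15
Reactants: 18 2,4-dihydroxy-6-[(S,3E,5E)-9-hydroxy-5,7-dimethylnona-3,5-dien-1-yn-1-yl]-3-methylbenzaldehyde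
Product: 20 2,4-dihydroxy-6-[(S,3E,5E)-9-hydroxy-5,7-dimethyl-2-oxonona-3,5-dien-1-yl]-3-methylbenzaldehyde, via 2-benzopyrylium trifluoroacetate 19 (not isolated)
Conditions: Au(OAc)3 (5 mol%), TFA/ClCH2CH2Cl 1:10, rt, 10 min; then MeCN/KH2PO4–K2HPO4 buffer pH 7, rt
Reagents that add atoms: water, O
Why: Gold-catalysed 6-endo-dig cycloisomerisation of the o-alkynylbenzaldehyde gives the 2-benzopyrylium salt, and its hydrolytic ring-opening at pH 7 amounts to an aldehyde-directed alkyne hydration that places the ketone on the carbon remote from the arene.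

Step 16
Reactants: 20 2,4-dihydroxy-6-[(S,3E,5E)-9-hydroxy-5,7-dimethyl-2-oxonona-3,5-dien-1-yl]-3-methylbenzaldehyde
Product: 22 (S)-7-hydroxy-3-[(S,1E,3E)-7-hydroxy-3,5-dimethylhepta-1,3-dien-1-yl]-7-methyl-6H-isochromene-6,8(7H)-dione, via o-quinol 21 (not isolated)
Conditions: FAD-dependent monooxygenase (7S-selective homologue, AfoD type, clarified E. coli lysate), NADP+ (2 mol%), Na2HPO3, phosphite dehydrogenase, air, KH2PO4/K2HPO4 buffer pH 8.0, DMSO (5% v/v), 30 °C; EtOAc extraction at pH 5
Reagents that add atoms: dioxygen, O=O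
Why: Enzymatic hydroxylative dearomatisation by the flavin-dependent monooxygenase hydroxylates the methyl-bearing ring carbon on one face only, which sets C7, and the o-quinol then closes the pyran ring by attack of the side-chain ketone enol on the aldehyde and loss of water; the substrate differs from the natural substrate class of these enzymes only by its terminal hydroxyl.

Step 17
Reactants: 22 (S)-7-hydroxy-3-[(S,1E,3E)-7-hydroxy-3,5-dimethylhepta-1,3-dien-1-yl]-7-methyl-6H-isochromene-6,8(7H)-dione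
Product: 23 (S)-3-[(S,1E,3E)-3,5-dimethyl-7-((triethylsilyl)oxy)hepta-1,3-dien-1-yl]-7-methyl-7-((triethylsilyl)oxy)-6H-isochromene-6,8(7H)-dione
Conditions: TESOTf (3 equiv), 2,6-lutidine (5 equiv), CH2Cl2, −78 to −20 °C
Reagents that add atoms: triethylsilyl trifluoromethanesulfonate (TESOTf), CC[Si](CC)(CC)OS(=O)(=O)C(F)(F)F
Why: Silyl triflate silylation caps the primary and the hindered tertiary hydroxyl in one operation, and the bulky C7 silyl ether becomes the control element for the C8 reduction.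

Step 18
Reactants: 23 (S)-3-[(S,1E,3E)-3,5-dimethyl-7-((triethylsilyl)oxy)hepta-1,3-dien-1-yl]-7-methyl-7-((triethylsilyl)oxy)-6H-isochromene-6,8(7H)-dione
Product: 24 (R)-5-chloro-3-[(S,1E,3E)-3,5-dimethyl-7-((triethylsilyl)oxy)hepta-1,3-dien-1-yl]-7-methyl-7-((triethylsilyl)oxy)-6H-isochromene-6,8(7H)-dione
Conditions: NCS (1.05 equiv), MeCN, 0 °C to rt, dark
Reagents that add atoms: N-chlorosuccinimide (NCS), O=C1CCC(=O)N1Cl
Why: Electrophilic chlorination takes place at C5, the nucleophilic α-carbon of the extended vinylogous ester, as in O-capped azaphilones of the sclerotiorin type; the C7 descriptor changes from S to R only because chlorine raises the priority of C6.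

Step 19
Reactants: 24 (R)-5-chloro-3-[(S,1E,3E)-3,5-dimethyl-7-((triethylsilyl)oxy)hepta-1,3-dien-1-yl]-7-methyl-7-((triethylsilyl)oxy)-6H-isochromene-6,8(7H)-dione
Product: 25 (7R,8R)-5-chloro-3-[(S,1E,3E)-3,5-dimethyl-7-((triethylsilyl)oxy)hepta-1,3-dien-1-yl]-8-hydroxy-7-methyl-7-((triethylsilyl)oxy)-7,8-dihydro-6H-isochromen-6-one
Conditions: NaBH4 (1.0 equiv), CeCl3·7H2O, MeOH/THF, −78 °C
Reagents that add atoms: none
Why: Luche 1,2-reduction should take the C8 carbonyl (a simple vinylogous ester) in preference to the C6 carbonyl (deactivated by pyrylium-olate delocalisation), with hydride adding anti to the bulky, electronegative C7 silyloxy group (polar Felkin–Anh), which sets C8 (R) with its hydroxyl cis to the C7 oxygen.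

Step 20
Reactants: 25 (7R,8R)-5-chloro-3-[(S,1E,3E)-3,5-dimethyl-7-((triethylsilyl)oxy)hepta-1,3-dien-1-yl]-8-hydroxy-7-methyl-7-((triethylsilyl)oxy)-7,8-dihydro-6H-isochromen-6-one
Product: 26 (7R,8R)-5-chloro-7,8-dihydroxy-3-[(S,1E,3E)-7-hydroxy-3,5-dimethylhepta-1,3-dien-1-yl]-7-methyl-7,8-dihydro-6H-isochromen-6-one
Conditions: HF·pyridine, pyridine, THF, 0 °C to rt
Reagents that add atoms: none
Why: Buffered fluoride desilylation removes both triethylsilyl ethers under near-neutral conditions that spare the acid-labile C8 allylic alcohol and the base-sensitive pyranone.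

## Compound list

1 | 3-methylenedihydrofuran-2(3H)-one | C=C1CCOC1=O | starting material
2 | (S)-3-methyldihydrofuran-2(3H)-one | C[C@H]1CCOC1=O | intermediate
3 | (S)-4-hydroxy-N-methoxy-N,2-dimethylbutanamide | CON(C)C(=O)[C@@H](C)CCO | intermediate
4 | (S)-4-((tert-butyldimethylsilyl)oxy)-N-methoxy-N,2-dimethylbutanamide | CON(C)C(=O)[C@@H](C)CCO[Si](C)(C)C(C)(C)C | intermediate
5 | (S)-4-((tert-butyldimethylsilyl)oxy)-2-methylbutanal | O=C[C@@H](C)CCO[Si](C)(C)C(C)(C)C | intermediate
6 | ethyl 2-(triphenylphosphoranylidene)propanoate | CCOC(=O)C(C)=P(c1ccccc1)(c1ccccc1)c1ccccc1 | starting material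
7 | ethyl (S,E)-6-((tert-butyldimethylsilyl)oxy)-2,4-dimethylhex-2-enoate | CCOC(=O)/C(C)=C/[C@@H](C)CCO[Si](C)(C)C(C)(C)C | intermediate
8 | (S,E)-6-((tert-butyldimethylsilyl)oxy)-2,4-dimethylhex-2-en-1-ol | OC/C(C)=C/[C@@H](C)CCO[Si](C)(C)C(C)(C)C | intermediate
9 | (S,E)-6-((tert-butyldimethylsilyl)oxy)-2,4-dimethylhex-2-enal | O=C/C(C)=C/[C@@H](C)CCO[Si](C)(C)C(C)(C)C | intermediate
10 | diethyl (3-(trimethylsilyl)prop-2-yn-1-yl)phosphonate | CCOP(=O)(CC#C[Si](C)(C)C)OCC | starting material
11 | tert-butyl{[(S,4E,6E)-3,5-dimethyl-9-(trimethylsilyl)nona-4,6-dien-8-yn-1-yl]oxy}dimethylsilane | CC(/C=C/C#C[Si](C)(C)C)=C\[C@@H](C)CCO[Si](C)(C)C(C)(C)C | intermediate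
12 | (S,4E,6E)-3,5-dimethylnona-4,6-dien-8-yn-1-ol | CC(/C=C/C#C)=C\[C@@H](C)CCO | intermediate
13 | 1,3-dimethoxy-2-methylbenzene | COc1cccc(OC)c1C | starting material
14 | 2-(3,5-dimethoxy-4-methylphenyl)-4,4,5,5-tetramethyl-1,3,2-dioxaborolane | COc1cc(B2OC(C)(C)C(C)(C)O2)cc(OC)c1C | intermediate
15 | 5-bromo-1,3-dimethoxy-2-methylbenzene | COc1cc(Br)cc(OC)c1C | intermediate
16 | 6-bromo-2,4-dimethoxy-3-methylbenzaldehyde | COc1cc(Br)c(C=O)c(OC)c1C | intermediate
17 | 6-bromo-2,4-dihydroxy-3-methylbenzaldehyde | Cc1c(O)cc(Br)c(C=O)c1O | intermediate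
18 | 2,4-dihydroxy-6-[(S,3E,5E)-9-hydroxy-5,7-dimethylnona-3,5-dien-1-yn-1-yl]-3-methylbenzaldehyde | CC(/C=C/C#Cc1cc(O)c(C)c(O)c1C=O)=C\[C@@H](C)CCO | intermediate
19 | 6,8-dihydroxy-3-[(S,1E,3E)-7-hydroxy-3,5-dimethylhepta-1,3-dien-1-yl]-7-methylisochromenylium 2,2,2-trifluoroacetate (not isolated) | CC(/C=C/c1cc2cc(O)c(C)c(O)c2c[o+]1)=C\[C@@H](C)CCO.[O-]C(=O)C(F)(F)F | intermediate
20 | 2,4-dihydroxy-6-[(S,3E,5E)-9-hydroxy-5,7-dimethyl-2-oxonona-3,5-dien-1-yl]-3-methylbenzaldehyde | CC(/C=C/C(=O)Cc1cc(O)c(C)c(O)c1C=O)=C\[C@@H](C)CCO | intermediate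
21 | (R)-2,3-dihydroxy-6-[(S,3E,5E)-9-hydroxy-5,7-dimethyl-2-oxonona-3,5-dien-1-yl]-3-methyl-4-oxocyclohexa-1,5-diene-1-carbaldehyde (o-quinol, not isolated) | CC(/C=C/C(=O)CC1=CC(=O)[C@](C)(O)C(O)=C1C=O)=C\[C@@H](C)CCO | intermediate
22 | (S)-7-hydroxy-3-[(S,1E,3E)-7-hydroxy-3,5-dimethylhepta-1,3-dien-1-yl]-7-methyl-6H-isochromene-6,8(7H)-dione | CC(/C=C/C1=CC2=CC(=O)[C@](C)(O)C(=O)C2=CO1)=C\[C@@H](C)CCO | intermediate
23 | (S)-3-[(S,1E,3E)-3,5-dimethyl-7-((triethylsilyl)oxy)hepta-1,3-dien-1-yl]-7-methyl-7-((triethylsilyl)oxy)-6H-isochromene-6,8(7H)-dione | CC(/C=C/C1=CC2=CC(=O)[C@](C)(O[Si](CC)(CC)CC)C(=O)C2=CO1)=C\[C@@H](C)CCO[Si](CC)(CC)CC | intermediate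
24 | (R)-5-chloro-3-[(S,1E,3E)-3,5-dimethyl-7-((triethylsilyl)oxy)hepta-1,3-dien-1-yl]-7-methyl-7-((triethylsilyl)oxy)-6H-isochromene-6,8(7H)-dione | CC(/C=C/C1=CC2=C(Cl)C(=O)[C@](C)(O[Si](CC)(CC)CC)C(=O)C2=CO1)=C\[C@@H](C)CCO[Si](CC)(CC)CC | intermediate
25 | (7R,8R)-5-chloro-3-[(S,1E,3E)-3,5-dimethyl-7-((triethylsilyl)oxy)hepta-1,3-dien-1-yl]-8-hydroxy-7-methyl-7-((triethylsilyl)oxy)-7,8-dihydro-6H-isochromen-6-one | CC(/C=C/C1=CC2=C(Cl)C(=O)[C@](C)(O[Si](CC)(CC)CC)[C@H](O)C2=CO1)=C\[C@@H](C)CCO[Si](CC)(CC)CC | intermediate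
26 | (7R,8R)-5-chloro-7,8-dihydroxy-3-[(S,1E,3E)-7-hydroxy-3,5-dimethylhepta-1,3-dien-1-yl]-7-methyl-7,8-dihydro-6H-isochromen-6-one | CC(/C=C/C1=CC2=C(Cl)C(=O)[C@](C)(O)[C@H](O)C2=CO1)=C\[C@@H](C)CCO | target

## Step count and risks

Total step count: 20.
Longest linear sequence: 16 steps (steps 1–9, then 14–20) from compound 1; the arene branch (steps 10–13) is 4 steps from compound 13.

The three steps most likely to fail:

Step 19 (C8 reduction). The hydride may attack C6, add 1,4 at C1, or give the trans-diol. The fallback replaces substrate control by a biocatalytic reduction and drops the silyl groups. It sets out from 22, which is chlorinated directly (NCS, MeCN, 0 °C) to (R)-5-chloro-7-hydroxy-3-[(S,1E,3E)-7-hydroxy-3,5-dimethylhepta-1,3-dien-1-yl]-7-methyl-6H-isochromene-6,8(7H)-dione F3. The C8 carbonyl of this compound is then reduced with an NADPH-dependent ketoreductase chosen from a panel for the 8R alcohol (NADP+ cat., isopropanol as terminal reductant, KH2PO4/K2HPO4 buffer pH 7, 30 °C). This comes back to the route at the target 26 and makes steps 17 and 20 unnecessary.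

Step 15 (cycloisomerisation and hydrolysis). The cationic dienyl benzopyrylium 19 may oligomerise in TFA, or its ring-opening may stall at the neutral quinoid form of 19. The fallback sets out from 18 and traps the cyclised species with methanol under neutral silver catalysis (AgOSO2CF3, 5 mol%, MeOH/CH2Cl2, rt). This gives the isolable mixed acetal 3-[(S,1E,3E)-7-hydroxy-3,5-dimethylhepta-1,3-dien-1-yl]-1-methoxy-7-methyl-1H-isochromene-6,8-diol F1 (both C1 epimers), which is purified. It is then unmasked in a separate operation with pyridinium p-toluenesulfonate in wet acetone at rt (acetal hydrolysis and ring-opening), coming back to the route at 20.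

Step 16 (enzymatic dearomatisation). Keto-aldehyde 20 may be turned over poorly, or the amine-reactive azaphilone 22 may be lost to lysate proteins at pH 8. The fallback changes the order of events: it sets out from alkyne 18 and runs the same monooxygenase system on it. The product, the o-quinol (R)-2,3-dihydroxy-6-[(S,3E,5E)-9-hydroxy-5,7-dimethylnona-3,5-dien-1-yn-1-yl]-3-methyl-4-oxocyclohexa-1,5-diene-1-carbaldehyde F2, cannot close the pyran ring by itself and is extracted intact. It is then cycloisomerised chemically (CuI, 10 mol%, MeCN/KH2PO4–K2HPO4 buffer pH 7.2, rt; 6-endo-dig addition of the formyl oxygen to the alkyne), coming back to the route at 22 and bypassing 20. Acceptance of the alkyne substrate by the enzyme is not established and would have to be tested.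

Further compounds
F1 | step 15 | 3-[(S,1E,3E)-7-hydroxy-3,5-dimethylhepta-1,3-dien-1-yl]-1-methoxy-7-methyl-1H-isochromene-6,8-diol (C1 epimers) | CC(/C=C/C1=Cc2cc(O)c(C)c(O)c2C(OC)O1)=C\[C@@H](C)CCO
F2 | step 16 | (R)-2,3-dihydroxy-6-[(S,3E,5E)-9-hydroxy-5,7-dimethylnona-3,5-dien-1-yn-1-yl]-3-methyl-4-oxocyclohexa-1,5-diene-1-carbaldehyde | CC(/C=C/C#CC1=CC(=O)[C@](C)(O)C(O)=C1C=O)=C\[C@@H](C)CCO
F3 | step 19 | (R)-5-chloro-7-hydroxy-3-[(S,1E,3E)-7-hydroxy-3,5-dimethylhepta-1,3-dien-1-yl]-7-methyl-6H-isochromene-6,8(7H)-dione | CC(/C=C/C1=CC2=C(Cl)C(=O)[C@](C)(O)C(=O)C2=CO1)=C\[C@@H](C)CCO
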